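The constants used here were drawn at random within sensible limits; what happens was integrated by code.

The pitfall was to count every dissolved Zb as product: the step to Ze has no way back, while Zf and Zg have one.

    Za + Zb ⇌ Zf (K1 = 10 L mol⁻¹, k1 = 0.26 L mol⁻¹ s⁻¹)
    Za + Zb ⇌ Zg (K2 = 26 L mol⁻¹, k2 = 0.12 L mol⁻¹ s⁻¹)
    Zd ⇌ Zb, rate k3*(cs3 - [Zb]) while solid is left; crystals form when [Zb] > cs3 (cs3 = 0.082 M, k3 = 9.0 × 10⁻⁴ s⁻¹)
    Zb → Ze (k4 = 0.0026 s⁻¹)
    Za ⇌ Zc (K5 = 0.89, k5 = 2.3 × 10⁻⁴ s⁻¹)

| flask | Za | Zd | time |
|---|---|---|---|
| summer | 0.10 M | 0.400 M | 40 min |
| winter | 0.20 M | 0.400 M | 40 min |
| dawn | 0.40 M | 0.400 M | 40 min |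
| dusk | 0.80 M | 0.400 M | 40 min |
| autumn | 1.5 M | 0.400 M | 40 min |

1. [Zf] at the end for summer, winter, dawn, dusk, autumn, in this order
2. how that number moves from the first to the last of them (falls all the way / rises, then falls / falls, then rises / hardly changes / rises all the way)

- solid, in amounts per volume of the solution: Zd
- at the start none of Zd is in solution
- "hardly changes" means that all values lie within two and a half points (for a concentration: within two and a half percent of the largest)
- run time (summer): 40 min

1. I followed one dissolved Zb in summer. Caught as Zf, it came back with a rate constant of 0.0260 s⁻¹, and caught as Zg, with 0.00462 s⁻¹. Both return rates were faster than one over the run time, so I took each bound form to stay near its equilibrium with Za and Zb, and the lasting loss of Zb to be Ze.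

2. My first way was the level. I defined the resting level as the c(Zb) at which dissolution just pays for the loss to Ze, a steady state, which came to dissolution coefficient times solubility over the sum of that coefficient and the Ze rate constant: 0.0211 M. With the bound forms filling alongside, I reckoned the time constant of that approach in summer at about 21.9 min, about half of the run, so I expected summer to end near the level. At that level, 56.8% of the Za not in Zc stayed free, and I reckoned 20.4% of the charge had gone to Zc. So summer's c(Zf) came to 0.00954 M.

3. My second way was the supply. At full drive, the run dissolved at most 0.177 M, and the equilibrium constants gave Zf 27.8% of what was bound, so c(Zf) came to 0.0492 M whatever the Za charge.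

4. The two ways parted, and each cheated somewhere. In summer, the supply way asked for more bound reagent than the 0.10 M of Za charged. In autumn, the level way asked for 0.515 M bound, more than the supply. So I took the smaller figure at each end: 0.00954 M for summer and 0.0492 M for autumn, a row that rises from first to last.

5. The forecast gave 0.0092 M, 0.018 M, 0.029 M, 0.036 M and 0.042 M, and its shape was "rises all the way", on the ground that “More Za therefore captures more of the dissolved reagent”. Its ends lay below mine.

6. The simulation gave 0.00915 M, 0.0171 M, 0.0281 M, 0.0381 M and 0.0442 M, and the row rises all the way.

In summer, c(Zb) stood at 0.0209 M after 40.0 min, against the resting level of 0.0211 M, with Zb made 1.02 times as fast as it was used up, each step taken net. In autumn, at the same time, c(Zb) was 0.00502 M, a quarter of that level, and Ze had reached 0.0150 M, less than the 0.0915 M of summer.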